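**Plan**

- Retrosynthesis: ring C is cut at O1–C2 and at C4–C4a, which leads back to aryl cinnamate 9, where O1 carries the C4 acyl carbon and C4a carries bromine. The O1–C4 ester bond is then cut to ring A bromophenol 4 and ring B cinnamic acid 8, and 8 at its aryl–vinyl bond.
- Enabling feature: in ring A (a resorcinol) O1 and C4a are ortho neighbours and C4a is para to the C7 oxygen, while C2–C3–C4 is a cinnamoyl unit. C4 can therefore be passed from O1 to C4a by an anionic acyl shift, and the freed O1 then adds to C2.
- Forward order: ring A is prenylated at C8 by an O-allylation/Claisen pair steered by the same bromine. Ring B is doubly ortho-prenylated as 4-iodophenol and extended to the acid. The halves are joined as the ester, and ring C, the only ring made, is closed last with all three prenyl groups present and no acid.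
- Stereochemistry: C2 arises racemic in the ring closure. The (2S) ketone is then selected by Ru-catalysed asymmetric transfer hydrogenation run as a kinetic resolution (catalyst control), and the final desilylation is buffered so that ring C is not reopened at C2.

Key step: step 8

Remark: tert-butyl 2-methylbut-3-en-2-yl carbonate is taken as a purchasable reagent (otherwise one step from 2-methylbut-3-en-2-ol and Boc2O).

**Route**

Step 1
Reactants: 1 4-bromobenzene-1,3-diol
Product: 2 2-bromo-5-(triisopropylsilyloxy)phenol
Conditions: TIPSCl (1.0 equiv), imidazole, DMF, −20 → 0 °C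
Reagents that add atoms: triisopropylsilyl chloride, CC(C)[Si](Cl)(C(C)C)C(C)C
Why: Silyl ether formation under imidazole catalysis should take the hydroxyl para to bromine, because the bulky silyl chloride is kept away from the hydroxyl flanked by bromine (sterically controlled monosilylation); the regioisomer and the bis-ether are removed by chromatography.

Step 2
Reactants: 2 2-bromo-5-(triisopropylsilyloxy)phenol
Product: 3 [4-bromo-3-(2-methylbut-3-en-2-yloxy)phenoxy]triisopropylsilane
Conditions: tert-butyl 2-methylbut-3-en-2-yl carbonate, Pd(PPh3)4 (cat.), THF, 0 °C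
Reagents that add atoms: tert-butyl 2-methylbut-3-en-2-yl carbonate, C=CC(C)(C)OC(=O)OC(C)(C)C
Why: Zerovalent palladium ionises the tertiary allylic carbonate and the phenoxide, formed by the released tert-butoxide, attacks the more substituted allyl terminus (decarboxylative Tsuji–Trost etherification), while at 0 °C oxidative addition into the electron-rich aryl bromide should not compete.

Step 3
Reactants: 3 [4-bromo-3-(2-methylbut-3-en-2-yloxy)phenoxy]triisopropylsilane
Product: 4 6-bromo-2-(3-methylbut-2-enyl)-3-(triisopropylsilyloxy)phenol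
Conditions: PhNEt2, 130 °C
Reagents that add atoms: none
Why: In this aromatic Claisen rearrangement the [3,3] shift can end productively only at the free ortho carbon between the two oxygens (the other ortho carbon bears bromine); it turns the 1,1-dimethylallyl unit into prenyl and, on tautomerisation, frees exactly the hydroxyl next to bromine.

Step 4
Reactants: 5 4-iodophenol
Product: 6 4-iodo-2,6-bis(3-methylbut-2-enyl)phenol
Conditions: NaH (2.2 equiv), prenyl bromide (2.2 equiv), toluene, 0 °C → rt
Reagents that add atoms: prenyl bromide (1-bromo-3-methylbut-2-ene), CC(C)=CCBr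
Why: In the non-polar medium the tight sodium phenoxide ion pair is alkylated at carbon (ortho C-allylation of a phenolate), twice in turn, and the para carbon is blocked by iodine.

Step 5
Reactants: 6 4-iodo-2,6-bis(3-methylbut-2-enyl)phenol
Product: 7 tert-butyl[4-iodo-2,6-bis(3-methylbut-2-enyl)phenoxy]dimethylsilane
Conditions: TBSCl, imidazole, DMF, rt
Reagents that add atoms: tert-butyldimethylsilyl chloride, CC(C)(C)[Si](C)(C)Cl
Why: Silyl ether formation; the tert-butyldimethylsilyl group is small enough to enter between the two prenyl groups and masks the phenol for the Heck reaction and the organolithium step.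

Step 6
Reactants: 7 tert-butyl[4-iodo-2,6-bis(3-methylbut-2-enyl)phenoxy]dimethylsilane
Product: 8 (E)-3-[4-(tert-butyldimethylsilyloxy)-3,5-bis(3-methylbut-2-enyl)phenyl]prop-2-enoic acid
Conditions: acrylic acid, Pd(OAc)2 (cat.), P(o-tol)3, Et3N, MeCN, 80 °C
Reagents that add atoms: acrylic acid, C=CC(=O)O
Why: Mizoroki–Heck reaction: zerovalent palladium inserts into the unhindered C–I bond, the acrylate inserts and syn β-hydride elimination gives the E acid, while the trisubstituted prenyl alkenes do not insert.

Step 7
Reactants: 4 6-bromo-2-(3-methylbut-2-enyl)-3-(triisopropylsilyloxy)phenol; 8 (E)-3-[4-(tert-butyldimethylsilyloxy)-3,5-bis(3-methylbut-2-enyl)phenyl]prop-2-enoic acid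
Product: 9 6-bromo-2-(3-methylbut-2-enyl)-3-(triisopropylsilyloxy)phenyl (E)-3-[4-(tert-butyldimethylsilyloxy)-3,5-bis(3-methylbut-2-enyl)phenyl]prop-2-enoate
Conditions: DCC, DMAP (cat.), CH2Cl2, 0 °C → rt
Reagents that add atoms: none
Why: Steglich esterification: the O-acylisourea is passed on by DMAP to the hindered phenol, and no acid chloride, hence no HCl that could add to the prenyl groups, is involved.

Step 8
Reactants: 9 6-bromo-2-(3-methylbut-2-enyl)-3-(triisopropylsilyloxy)phenyl (E)-3-[4-(tert-butyldimethylsilyloxy)-3,5-bis(3-methylbut-2-enyl)phenyl]prop-2-enoate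
Product: 12 (±)-2-[4-(tert-butyldimethylsilyloxy)-3,5-bis(3-methylbut-2-enyl)phenyl]-8-(3-methylbut-2-enyl)-7-(triisopropylsilyloxy)chroman-4-one, via aryllithium 10 (not isolated), via 2'-hydroxychalcone 11 (not isolated)
Conditions: t-BuLi (2.0 equiv), THF/Et2O, −100 → −40 °C; then AcOH (1.1 equiv), NaOAc, EtOH, 70 °C, same flask
Reagents that add atoms: none
Why: Proposed new method: Br–Li exchange at C4a (faster at −100 °C than addition of t-BuLi to the enoate; the second equivalent destroys t-BuBr so that no alkyllithium remains) gives aryllithium 10, whose carbanion lies next to the ester carbonyl in the preferred s-trans ester conformer and attacks it (4-exo-trig, transient benzoxete alkoxide) rather than the remote β-carbon; ring opening moves C4 from O1 to C4a and leaves the lithium phenoxide of chalcone 11. The closest known reaction type is the metal–halogen-exchange-induced anionic Fries rearrangement of ortho-haloaryl benzoates, here extended to a cinnamate and coupled in one flask to the classical acetate-buffered isomerisation of a 2'-hydroxychalcone to a flavanone. After protonation, the phenol O1 adds to C2 in a 6-endo-trig oxa-Michael closure of ring C, which the weakly basic protic medium shifts to the flavanone side. C2 arises without control, as the racemate, because this closure is reversible; its configuration is selected in step 9. The acylation site needs no directing effect since the bromine fixes it at the carbon para to the C7 silyl ether, and the silyl ethers and the three prenyl groups should be inert to the cold organolithium and to the buffer.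

Step 9
Reactants: 12 (±)-2-[4-(tert-butyldimethylsilyloxy)-3,5-bis(3-methylbut-2-enyl)phenyl]-8-(3-methylbut-2-enyl)-7-(triisopropylsilyloxy)chroman-4-one
Product: 13 (2S)-2-[4-(tert-butyldimethylsilyloxy)-3,5-bis(3-methylbut-2-enyl)phenyl]-8-(3-methylbut-2-enyl)-7-(triisopropylsilyloxy)chroman-4-one
Conditions: RuCl[(R,R)-TsDPEN](p-cymene) (cat.), HCO2H/Et3N (5:2), EtOAc, rt, stopped just past half conversion
Reagents that add atoms: none
Why: Noyori asymmetric transfer hydrogenation run as a kinetic resolution: the (R,R) catalyst should reduce the (2R) ketone to the cis (2R,4R) alcohol (equatorial aryl) far faster than it reduces the (2S) ketone, so the ketone recovered just past half conversion should be (2S) (catalyst control), and the Ru hydride does not touch isolated prenyl alkenes or silyl ethers.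

Step 10
Reactants: 13 (2S)-2-[4-(tert-butyldimethylsilyloxy)-3,5-bis(3-methylbut-2-enyl)phenyl]-8-(3-methylbut-2-enyl)-7-(triisopropylsilyloxy)chroman-4-one
Product: 14 sophoranone, (2S)-7-hydroxy-2-[4-hydroxy-3,5-bis(3-methylbut-2-enyl)phenyl]-8-(3-methylbut-2-enyl)chroman-4-one
Conditions: TBAF, AcOH (1:1, 2.5 equiv each), THF, 0 °C → rt
Reagents that add atoms: none
Why: Fluoride-induced cleavage of both aryl silyl ethers; the acetic acid buffer protonates each phenoxide as it forms, so that neither retro-oxa-Michael opening at C2 nor acid-induced cyclisation of the ortho-prenyl phenols should occur.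

**Compound list**

1 | 4-bromobenzene-1,3-diol (4-bromoresorcinol) | Oc1ccc(Br)c(O)c1 | starting material
2 | 2-bromo-5-(triisopropylsilyloxy)phenol | Oc1cc(O[Si](C(C)C)(C(C)C)C(C)C)ccc1Br | intermediate
3 | [4-bromo-3-(2-methylbut-3-en-2-yloxy)phenoxy]triisopropylsilane | C=CC(C)(C)Oc1cc(O[Si](C(C)C)(C(C)C)C(C)C)ccc1Br | intermediate
4 | 6-bromo-2-(3-methylbut-2-enyl)-3-(triisopropylsilyloxy)phenol | CC(C)=CCc1c(O)c(Br)ccc1O[Si](C(C)C)(C(C)C)C(C)C | intermediate
5 | 4-iodophenol | Oc1ccc(I)cc1 | starting material
6 | 4-iodo-2,6-bis(3-methylbut-2-enyl)phenol | CC(C)=CCc1cc(I)cc(CC=C(C)C)c1O | intermediate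
7 | tert-butyl[4-iodo-2,6-bis(3-methylbut-2-enyl)phenoxy]dimethylsilane | CC(C)=CCc1cc(I)cc(CC=C(C)C)c1O[Si](C)(C)C(C)(C)C | intermediate
8 | (E)-3-[4-(tert-butyldimethylsilyloxy)-3,5-bis(3-methylbut-2-enyl)phenyl]prop-2-enoic acid | CC(C)=CCc1cc(/C=C/C(=O)O)cc(CC=C(C)C)c1O[Si](C)(C)C(C)(C)C | intermediate
9 | 6-bromo-2-(3-methylbut-2-enyl)-3-(triisopropylsilyloxy)phenyl (E)-3-[4-(tert-butyldimethylsilyloxy)-3,5-bis(3-methylbut-2-enyl)phenyl]prop-2-enoate | CC(C)=CCc1cc(/C=C/C(=O)Oc2c(Br)ccc(O[Si](C(C)C)(C(C)C)C(C)C)c2CC=C(C)C)cc(CC=C(C)C)c1O[Si](C)(C)C(C)(C)C | intermediate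
10 | aryllithium: ester 9 with lithium in place of bromine | CC(C)=CCc1cc(/C=C/C(=O)Oc2c([Li])ccc(O[Si](C(C)C)(C(C)C)C(C)C)c2CC=C(C)C)cc(CC=C(C)C)c1O[Si](C)(C)C(C)(C)C | intermediate
11 | (E)-1-[2-hydroxy-3-(3-methylbut-2-enyl)-4-(triisopropylsilyloxy)phenyl]-3-[4-(tert-butyldimethylsilyloxy)-3,5-bis(3-methylbut-2-enyl)phenyl]prop-2-en-1-one | CC(C)=CCc1cc(/C=C/C(=O)c2ccc(O[Si](C(C)C)(C(C)C)C(C)C)c(CC=C(C)C)c2O)cc(CC=C(C)C)c1O[Si](C)(C)C(C)(C)C | intermediate
12 | (±)-2-[4-(tert-butyldimethylsilyloxy)-3,5-bis(3-methylbut-2-enyl)phenyl]-8-(3-methylbut-2-enyl)-7-(triisopropylsilyloxy)chroman-4-one | CC(C)=CCc1cc(C2CC(=O)c3ccc(O[Si](C(C)C)(C(C)C)C(C)C)c(CC=C(C)C)c3O2)cc(CC=C(C)C)c1O[Si](C)(C)C(C)(C)C | intermediate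
13 | (2S)-2-[4-(tert-butyldimethylsilyloxy)-3,5-bis(3-methylbut-2-enyl)phenyl]-8-(3-methylbut-2-enyl)-7-(triisopropylsilyloxy)chroman-4-one | CC(C)=CCc1cc([C@@H]2CC(=O)c3ccc(O[Si](C(C)C)(C(C)C)C(C)C)c(CC=C(C)C)c3O2)cc(CC=C(C)C)c1O[Si](C)(C)C(C)(C)C | intermediate
14 | sophoranone, (2S)-7-hydroxy-2-[4-hydroxy-3,5-bis(3-methylbut-2-enyl)phenyl]-8-(3-methylbut-2-enyl)chroman-4-one | CC(C)=CCc1cc([C@@H]2CC(=O)c3ccc(O)c(CC=C(C)C)c3O2)cc(CC=C(C)C)c1O | target

**Step count and risks**

Total step count: 10. Longest linear sequence: 7 steps (1 → 2 → 3 → 4 → 9 → 12 → 13 → 14; the branch from 5 is equally long).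

Steps most likely to fail:

Step 8 (proposed new method). The alkyllithium or aryllithium 10 may add to the enoate or to the enone as it forms, or the aryl carbanion may attack the β-carbon (conjugate six-membered closure) instead of the carbonyl, so that the acyl shift is lost. The fallback uses known chemistry, sets out from 8 and 4 and comes back at 12. Acid 8 is condensed with N,O-dimethylhydroxylamine hydrochloride (EDC·HCl, N-methylmorpholine, CH2Cl2) to (E)-N-methoxy-N-methyl-3-[4-(tert-butyldimethylsilyloxy)-3,5-bis(3-methylbut-2-enyl)phenyl]prop-2-enamide F1. Phenol 4 is deprotonated with MeLi and then subjected to Br–Li exchange with t-BuLi (THF, −78 °C) to give lithium 6-lithio-2-(3-methylbut-2-enyl)-3-(triisopropylsilyloxy)phenoxide F2. F2 is added to F1 (Weinreb ketone synthesis) and gives, after work-up, chalcone 11, now isolated. Chalcone 11 is isomerised to 12 with NaOAc in EtOH at reflux.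

Step 9. The amine of the reducing medium may open and reclose ring C at C2 while the reduction runs, so that the recovered ketone loses enantiomeric purity. The fallback turns this equilibration to use; it sets out from 12 and comes back at 13. Racemate 12 is reduced to full conversion with RuCl[(S,S)-TsDPEN](p-cymene) and HCO2H/DBU in MeCN at 40 °C (asymmetric transfer hydrogenation with dynamic kinetic resolution through the ring-opened phenoxide enone). This should funnel both enantiomers into (2S,4S)-2-[4-(tert-butyldimethylsilyloxy)-3,5-bis(3-methylbut-2-enyl)phenyl]-8-(3-methylbut-2-enyl)-7-(triisopropylsilyloxy)chroman-4-ol F3. F3 is oxidised back to ketone 13 with Dess–Martin periodinane and NaHCO3 in CH2Cl2.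

Step 3. The sigmatropic shift may be diverted, by onward migration of the allyl group to the carbon para to the oxygen (as the 1,1-dimethylallyl isomer) or by loss of isoprene with return to 2. The fallback avoids the rearrangement; it sets out from 2 and comes back at 4. The sodium phenoxide of 2 (NaH, toluene) is alkylated at carbon with prenyl bromide at rt, the tight ion pair directing the halide to the only free ortho carbon. No new compound is made on the way.

Further compounds
F1 | step 8 | (E)-N-methoxy-N-methyl-3-[4-(tert-butyldimethylsilyloxy)-3,5-bis(3-methylbut-2-enyl)phenyl]prop-2-enamide | CC(C)=CCc1cc(/C=C/C(=O)N(C)OC)cc(CC=C(C)C)c1O[Si](C)(C)C(C)(C)C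
F2 | step 8 | lithium 6-lithio-2-(3-methylbut-2-enyl)-3-(triisopropylsilyloxy)phenoxide | CC(C)=CCc1c(O[Li])c([Li])ccc1O[Si](C(C)C)(C(C)C)C(C)C
F3 | step 9 | (2S,4S)-2-[4-(tert-butyldimethylsilyloxy)-3,5-bis(3-methylbut-2-enyl)phenyl]-8-(3-methylbut-2-enyl)-7-(triisopropylsilyloxy)chroman-4-ol | CC(C)=CCc1cc([C@@H]2C[C@H](O)c3ccc(O[Si](C(C)C)(C(C)C)C(C)C)c(CC=C(C)C)c3O2)cc(CC=C(C)C)c1O[Si](C)(C)C(C)(C)C
F0 | step 3 | none | none
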